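**Plan**

- Retrosynthesis: the two O–CH3 bonds that mask the 4- and 6-hydroxyls are cut first. Then the aryl–C(=O) bond and the aryl–O bond on the neighbouring ring carbon are cut together, giving 3,5-dimethoxybenzyne and 11-phenylundecanoic acid.
- Enabling feature: the ketone-bearing ring carbon and one hydroxyl-bearing ring carbon are adjacent, and the other two ring oxygens sit ortho and para to the ketone. These are C3 and C5 of a benzyne whose triple bond spans the first two carbons.
- Forward: 3,5-dimethoxyphenol is taken through ortho-bromination, O-silylation and retro-Brook/triflation to the ortho-silyl aryl triflate. Fluoride then releases the aryne, which takes up the intact acid as acyl plus oxygen, and BBr3 frees the two remaining phenols.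
- No ring is built (the benzene ring comes with the phenol) and the target has no stereocentre, so no stereocontrol is needed.

Key step: step 4

Assumption: 3,5-dimethoxyphenol and 11-phenylundecanoic acid are both taken as purchasable compounds.

**Step 1**
Reactants: 1 3,5-dimethoxyphenol
Product: 2 2-bromo-3,5-dimethoxyphenol
Conditions: NBS (1.0 equiv), CH2Cl2, −78 °C to rt
Reagents that add atoms: N-bromosuccinimide, O=C1CCC(=O)N1Br
Why: Electrophilic aromatic bromination, in which the free hydroxyl is the strongest activator and the position para to it is flanked by two methoxy groups, so one equivalent of NBS at low temperature should brominate mainly ortho to the hydroxyl, with the 4-bromo isomer removed by chromatography.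

**Step 2**
Reactants: 2 2-bromo-3,5-dimethoxyphenol
Product: 3 (2-bromo-3,5-dimethoxyphenoxy)trimethylsilane
Conditions: HMDS, THF, 70 °C; evaporation
Reagents that add atoms: hexamethyldisilazane, C[Si](C)(C)N[Si](C)(C)C
Why: O-silylation of a phenol with hexamethyldisilazane gives only a volatile by-product, so the moisture-sensitive silyl ether can be carried on crude after evaporation.

**Step 3**
Reactants: 3 (2-bromo-3,5-dimethoxyphenoxy)trimethylsilane
Product: 6 3,5-dimethoxy-2-(trimethylsilyl)phenyl trifluoromethanesulfonate, via [2,4-dimethoxy-6-(trimethylsilyloxy)phenyl]lithium 4 (not isolated), via lithium 3,5-dimethoxy-2-(trimethylsilyl)phenoxide 5 (not isolated)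
Conditions: n-BuLi, THF, −100 °C; then Tf2O, −100 to −78 °C
Reagents that add atoms: trifluoromethanesulfonic anhydride, O=S(=O)(OS(=O)(=O)C(F)(F)F)C(F)(F)F; n-butyllithium, [Li]CCCC (its lithium is carried only by 4 and 5)
Why: Bromine–lithium exchange gives aryllithium 4, which should undergo 1,3 oxygen-to-carbon silyl migration (retro-Brook rearrangement) to phenoxide 5, and this is triflated in the same flask, the standard entry to ortho-silyl aryl triflates.

**Step 4**
Reactants: 6 3,5-dimethoxy-2-(trimethylsilyl)phenyl trifluoromethanesulfonate; 7 11-phenylundecanoic acid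
Product: 10 1-(2-hydroxy-4,6-dimethoxyphenyl)-11-phenylundecan-1-one, via cesium 11-phenylundecanoate 8 (not isolated), via 3,5-dimethoxybenzyne 9 (not isolated)
Conditions: CsF (4 equiv), 6 (1.5 equiv), THF, 125 °C, sealed tube; aq. NH4Cl work-up
Reagents that add atoms: cesium fluoride, [Cs+].[F-] (supplies only the cesium of intermediate 8; no atom of it stays in 10)
Why: Fluoride attacks the silicon of 6 and triflate departs to give aryne 9, while CsF turns acid 7 into carboxylate 8. The carboxylate oxygen adds to the aryne carbon meta to the flanking methoxy group (the former C–OTf carbon), because the methoxy-induced distortion makes that terminus the more electrophilic one and places the developing carbanion next to the inductively withdrawing C–O bond. That ortho carbanion attacks the neighbouring ester carbonyl through a four-membered benzoxete alkoxide, which opens to the ketone and a chelated phenoxide, so the aryl–O and aryl–C(=O) bonds end up on adjacent carbons and the acid proton finally rests on the new phenol. This is the known insertion of arynes into the C–O bond of carboxylic acids to give ortho-hydroxyaryl ketones, an aryne counterpart of the anionic ortho-Fries acyl shift. No ring is closed and no stereocentre is formed. The step needs site-selective addition, secured by the 3-methoxy group, and acyl transfer faster than protonation of the aryl anion, favoured by the high temperature, the aprotic medium and the slow aryne release from sparingly soluble CsF.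

**Step 5**
Reactants: 10 1-(2-hydroxy-4,6-dimethoxyphenyl)-11-phenylundecan-1-one
Product: 11 11-phenyl-1-(2,4,6-trihydroxyphenyl)undecan-1-one
Conditions: BBr3 (6 equiv), CH2Cl2, −78 °C to rt; then MeOH, H2O
Reagents that add atoms: none
Why: Lewis-acid cleavage of aryl methyl ethers with boron tribromide should remove the chelated ortho methyl quickly and the para methyl with excess reagent and time, while the ketone, the saturated chain and the terminal phenyl ring are inert.

**Compound list**

1 | 3,5-dimethoxyphenol | COc1cc(O)cc(OC)c1 | starting material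
2 | 2-bromo-3,5-dimethoxyphenol | COc1cc(O)c(Br)c(OC)c1 | intermediate
3 | (2-bromo-3,5-dimethoxyphenoxy)trimethylsilane | COc1cc(O[Si](C)(C)C)c(Br)c(OC)c1 | intermediate
4 | [2,4-dimethoxy-6-(trimethylsilyloxy)phenyl]lithium | COc1cc(O[Si](C)(C)C)c([Li])c(OC)c1 | intermediate
5 | lithium 3,5-dimethoxy-2-(trimethylsilyl)phenoxide | COc1cc([O-])c([Si](C)(C)C)c(OC)c1.[Li+] | intermediate
6 | 3,5-dimethoxy-2-(trimethylsilyl)phenyl trifluoromethanesulfonate | COc1cc(OC)c([Si](C)(C)C)c(OS(=O)(=O)C(F)(F)F)c1 | intermediate
7 | 11-phenylundecanoic acid | OC(=O)CCCCCCCCCCc1ccccc1 | starting material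
8 | cesium 11-phenylundecanoate | [Cs+].[O-]C(=O)CCCCCCCCCCc1ccccc1 | intermediate
9 | 3,5-dimethoxybenzyne | COC1=CC(OC)=CC#C1 | intermediate
10 | 1-(2-hydroxy-4,6-dimethoxyphenyl)-11-phenylundecan-1-one | COc1cc(O)c(C(=O)CCCCCCCCCCc2ccccc2)c(OC)c1 | intermediate
11 | 11-phenyl-1-(2,4,6-trihydroxyphenyl)undecan-1-one | O=C(CCCCCCCCCCc1ccccc1)c1c(O)cc(O)cc1O | target

**Totals**

Total step count: 5. Longest linear sequence: 5 steps (1 → 2 → 3 → 6 → 10 → 11); acid 7 enters at step 4.

**Steps most likely to fail**

Step 4. Protonation of the aryl anion may outrun acyl transfer and stop the sequence at the O-aryl ester, or addition to the aryne may lose site selectivity. The fallback sets out from phenol 1 and acid 7 and uses a Fries rearrangement. DCC/DMAP coupling in CH2Cl2 should give 3,5-dimethoxyphenyl 11-phenylundecanoate F1. Heating F1 in BF3·OEt2 at about 90 °C, followed by aqueous work-up, should move the acyl group to the ring carbon between the oxygen and a methoxy group, returning to the route at ketone 10. F1 is also the ester that simple O–H addition in step 4 would give, so any of it isolated there could be put through the same rearrangement.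

Step 1. Bromination may show poor site selectivity between the positions ortho and para to the hydroxyl, or run on to dibromide. The fallback sets out from phenol 1, places silicon by directed ortho-metalation and avoids bromine altogether.
- Carbamoylation with ClC(O)NEt2 and NaH in THF should give 3,5-dimethoxyphenyl N,N-diethylcarbamate F2.
- s-BuLi/TMEDA in THF at −78 °C should lithiate the position between the carbamate and a methoxy group, where both directing groups cooperate, to give [2-(diethylcarbamoyloxy)-4,6-dimethoxyphenyl]lithium F3.
- TMSCl would trap F3 as 3,5-dimethoxy-2-(trimethylsilyl)phenyl N,N-diethylcarbamate F4.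
- LiAlH4 in refluxing THF should cleave the carbamate to 3,5-dimethoxy-2-(trimethylsilyl)phenol F5.
- Tf2O and pyridine in CH2Cl2 at 0 °C would bring the sequence back to the route at silyl triflate 6, bypassing 2 and 3.

Step 5. Ether cleavage may stall at the para methoxy group, or the strong Lewis acid may cause loss of the acyl group from the electron-rich ring. The fallback sets out from acid 7 and changes the masking group to benzyl, so the end-game becomes a neutral hydrogenolysis.
- Purchased 3,5-bis(benzyloxy)phenol F6 would be brominated with NBS to 3,5-bis(benzyloxy)-2-bromophenol F7 and silylated with HMDS to [3,5-bis(benzyloxy)-2-bromophenoxy]trimethylsilane F8.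
- n-BuLi at −100 °C would take F8 through [2,4-bis(benzyloxy)-6-(trimethylsilyloxy)phenyl]lithium F9 and lithium 3,5-bis(benzyloxy)-2-(trimethylsilyl)phenoxide F10, and Tf2O would give 3,5-bis(benzyloxy)-2-(trimethylsilyl)phenyl trifluoromethanesulfonate F11.
- CsF in THF at 125 °C with acid 7 (through carboxylate 8) would release 3,5-bis(benzyloxy)benzyne F12 and should give 1-[2,4-bis(benzyloxy)-6-hydroxyphenyl]-11-phenylundecan-1-one F13.
- H2 over Pd/C in EtOAc at rt would remove both benzyl groups and return to the route at target 11. The hydrogen-bonded aryl ketone is expected to survive these conditions.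

**Further compounds**

F1 | step 4 | 3,5-dimethoxyphenyl 11-phenylundecanoate | COc1cc(OC)cc(OC(=O)CCCCCCCCCCc2ccccc2)c1
F2 | step 1 | 3,5-dimethoxyphenyl N,N-diethylcarbamate | CCN(CC)C(=O)Oc1cc(OC)cc(OC)c1
F3 | step 1 | [2-(diethylcarbamoyloxy)-4,6-dimethoxyphenyl]lithium | CCN(CC)C(=O)Oc1cc(OC)cc(OC)c1[Li]
F4 | step 1 | 3,5-dimethoxy-2-(trimethylsilyl)phenyl N,N-diethylcarbamate | CCN(CC)C(=O)Oc1cc(OC)cc(OC)c1[Si](C)(C)C
F5 | step 1 | 3,5-dimethoxy-2-(trimethylsilyl)phenol | COc1cc(O)c([Si](C)(C)C)c(OC)c1
F6 | step 5 | 3,5-bis(benzyloxy)phenol | Oc1cc(OCc2ccccc2)cc(OCc2ccccc2)c1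
F7 | step 5 | 3,5-bis(benzyloxy)-2-bromophenol | Oc1cc(OCc2ccccc2)cc(OCc2ccccc2)c1Br
F8 | step 5 | [3,5-bis(benzyloxy)-2-bromophenoxy]trimethylsilane | C[Si](C)(C)Oc1cc(OCc2ccccc2)cc(OCc2ccccc2)c1Br
F9 | step 5 | [2,4-bis(benzyloxy)-6-(trimethylsilyloxy)phenyl]lithium | C[Si](C)(C)Oc1cc(OCc2ccccc2)cc(OCc2ccccc2)c1[Li]
F10 | step 5 | lithium 3,5-bis(benzyloxy)-2-(trimethylsilyl)phenoxide | [Li+].[O-]c1cc(OCc2ccccc2)cc(OCc2ccccc2)c1[Si](C)(C)C
F11 | step 5 | 3,5-bis(benzyloxy)-2-(trimethylsilyl)phenyl trifluoromethanesulfonate | C[Si](C)(C)c1c(OS(=O)(=O)C(F)(F)F)cc(OCc2ccccc2)cc1OCc1ccccc1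
F12 | step 5 | 3,5-bis(benzyloxy)benzyne | C(OC1=CC(OCc2ccccc2)=CC#C1)c1ccccc1
F13 | step 5 | 1-[2,4-bis(benzyloxy)-6-hydroxyphenyl]-11-phenylundecan-1-one | O=C(CCCCCCCCCCc1ccccc1)c1c(O)cc(OCc2ccccc2)cc1OCc1ccccc1
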